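In a one-step world Sunday's electrophile would have a half-life of 0.066 min against the nucleophile as charged and end as target, but these flasks have other steps.

    electrophile + nucleophile → acid set free + target (k1 = 73.0 /M/s)
    nucleophile + acid set free ⇌ protonated nucleophile, settled at all times (K2 = 1.0 × 10⁶ /M)
    2 nucleophile → self-condensation product (k3 = 37.5 /M/s)
    electrophile + acid set free → side product (k4 = 12.7 /M/s)

common to all: time 4.0 min

| flask | electrophile | nucleophile | remark |
|---|---|---|---|
| Saturday's | 0.0020 M | 2.40 mM (fed, over 2.5 min) | all else is in the flask from the start; the feed brings no volume worth counting |
| Sunday's | 0.0020 M | 2.40 mM | everything together at the start |
| Monday's | 0.0020 M (fed, over 2.5 min) | 2.40 mM | all else is in the flask from the start; the feed brings no volume worth counting |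

- the flask that comes out highest in amount of side product, in percent of the electrophile charged, or "all alike" when all lie within 1.5 percentage points (Saturday's / Sunday's / Monday's / all alike)
- side product at the end, in percent of the electrophile charged, Saturday's
- side product at the end, in percent of the electrophile charged, Sunday's
- side product at the end, in percent of the electrophile charged, Monday's

- a doubled species enters its step squared and goes two at a time
- run time (Saturday's): 4.0 min

I draw Sunday's curve of side product first. At the start c(nucleophile) falls on a time scale of 2.12 s, and the slope of side product starts near nothing, because free acid stays far below bound acid: the balance constant times c(nucleophile) is 2400. The knee comes later, when c(nucleophile) has sunk enough for free acid to climb. Each turn of the target step costs two nucleophile, one to react and one to catch the acid, so the nucleophile is the limiting reagent. It buys 60.0% of the electrophile as target, less what self-condensation takes, and I reckon with 40.0% of the electrophile remaining.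

Past the knee I follow free acid minus free nucleophile, setting self-condensation aside. Catching leaves this count unchanged, each turn of the target step adds two, each turn of the side step takes one, and electrophile stands in both rates. So the count stands still at the late ratio, c(acid set free) over c(nucleophile), equal to twice the target constant over the side constant: 11.5. There the side step runs twice as fast as the target step. With bound acid at half the nucleophile charge, the balance puts c(acid set free) near 1.17 × 10⁻⁴ M. Side product then forms at 0.0895 /min of the electrophile present, which falls at 0.134 /min in all. Counted from the start, with the delay of the knee set aside, this gives 11.1% for Sunday's. Putting Saturday's knee at the end of its feed gives 4.86%. Monday's I leave open, since its nucleophile has a first half-life of 5.56 s by self-condensation, shorter than the feed.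

The forecast names Sunday's, with 4% for Saturday's, 10% for Sunday's and 8% for Monday's, on the ground that “Side product forms only once free nucleophile has run out”.

The flasks give 3.57% for Saturday's, 10.6% for Sunday's and 6.44% for Monday's, so Sunday's is highest, as forecast. At the end of Saturday's, c(acid set free) over c(nucleophile) reads 8.39, below the late ratio of 11.5. The target step there runs at 0.69 times the side step, against 0.500 at the late ratio. In the flask charged with 0.0034 M of electrophile, the same reading at 4.00 min is 11.5, with side product at 7.83%.

All constants were chosen freely; the run is a simulation.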